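**Retrosynthetic overview**

1. Target 19 comes from its tris-MOM ether 18. In 18 the dihydropyran ring is cut across O1–C2 and C3–C4 (chroman numbering) into ortho-quinone methide 17, made from ortho-hydroxybenzyl alcohol 15, and isobutene 16 (inverse-demand hetero-Diels–Alder reaction).
2. Enabling feature: in ring B the chroman O1 sits on C8a and the C4 methylene on the neighbouring C4a, so O1–C8a–C4a–C4 is a latent 1-oxadiene; the C7 oxygen para to C4a stabilises it, and C2 with its two methyl groups plus C3 is isobutene.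
3. 15 comes from aldehyde 14, and 14 from ethynylphenol 7 and aryl iodide 12 by Pd/Cu coupling and 5-endo-dig closure of the furan ring (benzofuran C2–aryl and O1–C2 bonds).
4. 7 comes from 2,4,6-trihydroxybenzaldehyde 1: the 1,1-dimethylallyl group at benzofuran C7 is set by Claisen rearrangement of a prenyl ether whose other ortho site is blocked by the formyl group (later C3). 12 comes from 1-iodo-3,5-dimethoxybenzene 8 by Vilsmeier formylation (the formyl carbon becomes chroman C4).
5. Ring order: both benzene rings are bought; the furan ring is closed in step 8; the dihydropyran ring is closed last, in step 10.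

Key step: step 10

Remark: the target has no stereocentre and no stereogenic double bond, so no step has to set configuration; locants in the text are those of 1-benzofuran and 3,4-dihydro-2H-chromene as in the target.

**Route**

Step 1
Reactants: 1 2,4,6-trihydroxybenzaldehyde
Product: 2 2-hydroxy-4,6-bis(methoxymethoxy)benzaldehyde
Conditions: MOMCl (2.1 equiv), i-Pr2NEt, CH2Cl2, 0 °C to rt
Reagents that add atoms: chloromethyl methyl ether (MOMCl), COCCl
Why: O-alkylation of phenols (MOM protection), in which the para hydroxyl and one of the two equivalent ortho hydroxyls should react while the remaining one, held in a hydrogen bond to the formyl oxygen, stays free.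

Step 2
Reactants: 2 2-hydroxy-4,6-bis(methoxymethoxy)benzaldehyde, 3 1-bromo-3-methylbut-2-ene (prenyl bromide)
Product: 4 2,4-bis(methoxymethoxy)-6-[(3-methylbut-2-en-1-yl)oxy]benzaldehyde
Conditions: K2CO3, acetone, reflux
Reagents that add atoms: none
Why: Williamson ether synthesis on the only free phenol with a reactive allylic bromide.

Step 3
Reactants: 4 2,4-bis(methoxymethoxy)-6-[(3-methylbut-2-en-1-yl)oxy]benzaldehyde
Product: 6 2-hydroxy-4,6-bis(methoxymethoxy)-3-(2-methylbut-3-en-2-yl)benzaldehyde, via Claisen dienone 5 (not isolated)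
Conditions: PhNEt2, 190 °C, sealed tube, argon
Reagents that add atoms: none
Why: Aromatic Claisen rearrangement, in which the formyl group blocks one ortho carbon so that the allyl unit should be delivered with allylic inversion (as the 1,1-dimethylallyl group) to the only free ortho carbon, and tautomerisation of dienone 5 restores the phenol.

Step 4
Reactants: 6 2-hydroxy-4,6-bis(methoxymethoxy)-3-(2-methylbut-3-en-2-yl)benzaldehyde
Product: 7 2-ethynyl-3,5-bis(methoxymethoxy)-6-(2-methylbut-3-en-2-yl)phenol
Conditions: dimethyl (1-diazo-2-oxopropyl)phosphonate (2 equiv), K2CO3 (3 equiv), MeOH, 0 °C to rt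
Reagents that add atoms: dimethyl (1-diazo-2-oxopropyl)phosphonate, CC(=O)C(=[N+]=[N-])P(=O)(OC)OC
Why: Seyferth–Gilbert homologation in the Ohira–Bestmann variant should turn the aldehyde into the terminal alkyne under mild base that the MOM ethers and the alkene tolerate.

Step 5
Reactants: 8 1-iodo-3,5-dimethoxybenzene
Product: 10 2-iodo-4,6-dimethoxybenzaldehyde, via iminium chloride 9 (not isolated)
Conditions: POCl3, DMF, 0 to 70 °C; then H2O
Reagents that add atoms: N,N-dimethylformamide, CN(C)C=O; water, O
Why: Vilsmeier–Haack formylation, expected at the carbon para to one methoxy group and ortho to the other (next to iodine) rather than at the site flanked by two methoxy groups.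

Step 6
Reactants: 10 2-iodo-4,6-dimethoxybenzaldehyde
Product: 11 2,4-dihydroxy-6-iodobenzaldehyde
Conditions: BBr3 (3 equiv), CH2Cl2, −78 °C to rt; then H2O
Reagents that add atoms: none
Why: Lewis-acid cleavage of aryl methyl ethers, carried out before any acid-sensitive group is present.

Step 7
Reactants: 11 2,4-dihydroxy-6-iodobenzaldehyde
Product: 12 2-hydroxy-6-iodo-4-(methoxymethoxy)benzaldehyde
Conditions: MOMCl (1.05 equiv), i-Pr2NEt, CH2Cl2, 0 °C
Reagents that add atoms: chloromethyl methyl ether (MOMCl), COCCl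
Why: Selective O-alkylation (MOM protection) of the more acidic, non-chelated para hydroxyl, leaving the hydrogen-bonded ortho hydroxyl free.

Step 8
Reactants: 7 2-ethynyl-3,5-bis(methoxymethoxy)-6-(2-methylbut-3-en-2-yl)phenol, 12 2-hydroxy-6-iodo-4-(methoxymethoxy)benzaldehyde
Product: 14 2-[4,6-bis(methoxymethoxy)-7-(2-methylbut-3-en-2-yl)-1-benzofuran-2-yl]-6-hydroxy-4-(methoxymethoxy)benzaldehyde, via diarylalkyne 13 (not isolated)
Conditions: PdCl2(PPh3)2 (5 mol%), CuI (10 mol%), Et3N, DMF, rt then 60 °C
Reagents that add atoms: none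
Why: Sonogashira coupling with the ortho-formyl aryl iodide followed in the same flask by 5-endo-dig addition of the neighbouring phenoxide to the metal-activated alkyne; only the ring A hydroxyl is ortho to the alkyne, so a single benzofuran should result.

Step 9
Reactants: 14 2-[4,6-bis(methoxymethoxy)-7-(2-methylbut-3-en-2-yl)-1-benzofuran-2-yl]-6-hydroxy-4-(methoxymethoxy)benzaldehyde
Product: 15 3-[4,6-bis(methoxymethoxy)-7-(2-methylbut-3-en-2-yl)-1-benzofuran-2-yl]-2-(hydroxymethyl)-5-(methoxymethoxy)phenol
Conditions: NaBH4, THF/MeOH, 0 °C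
Reagents that add atoms: none
Why: Borohydride reduction of the aldehyde to the primary alcohol, to which alkenes, acetals and the benzofuran are inert; the low temperature should keep the ortho-hydroxybenzyl alcohol from ionising.

Step 10
Reactants: 15 3-[4,6-bis(methoxymethoxy)-7-(2-methylbut-3-en-2-yl)-1-benzofuran-2-yl]-2-(hydroxymethyl)-5-(methoxymethoxy)phenol, 16 2-methylprop-1-ene (isobutene)
Product: 18 2-[7-(methoxymethoxy)-2,2-dimethyl-3,4-dihydro-2H-chromen-5-yl]-4,6-bis(methoxymethoxy)-7-(2-methylbut-3-en-2-yl)-1-benzofuran, via ortho-quinone methide 17 (not isolated)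
Conditions: isobutene (large excess, condensed in), toluene, sealed tube, 160 °C
Reagents that add atoms: none
Why: Heating should dehydrate the ortho-hydroxybenzyl alcohol of 15 to ortho-quinone methide 17, whose 1-oxadiene O1=C8a–C4a=C4 adds isobutene in an inverse-electron-demand hetero-Diels–Alder reaction; the C4–C3 bond is well advanced in the asynchronous transition state and the O1–C2 bond to the carbon bearing the two methyl groups closes the ring. The closest known reaction type is the thermal cycloaddition of phenol-derived ortho-quinone methides with unactivated 1,1-disubstituted alkenes, which gives 2,2-disubstituted chromans. The dihydropyran ring is closed as a (4+2) cycloaddition, suprafacial on both partners, and rearomatisation of ring B drives it. No stereocentre is formed, since C2 carries two methyl groups and C3 and C4 are methylene groups. The step needs regioselectivity (oxygen to the disubstituted carbon), which follows from attack of the nucleophilic CH2 terminus of isobutene on the electrophilic methide carbon with tertiary cation character at C2, and site selectivity on ring B, which is fixed because the methide carbon is the former formyl carbon on C4a and only the ortho oxygen is free (the para oxygen at C7 is a MOM ether that stabilises the methide). It also needs chemoselectivity over the hindered vinyl group, the benzofuran C2=C3 bond and self-addition of 17, which the large excess of isobutene should secure.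

Step 11
Reactants: 18 2-[7-(methoxymethoxy)-2,2-dimethyl-3,4-dihydro-2H-chromen-5-yl]-4,6-bis(methoxymethoxy)-7-(2-methylbut-3-en-2-yl)-1-benzofuran
Product: 19 2-(7-hydroxy-2,2-dimethyl-3,4-dihydro-2H-chromen-5-yl)-7-(2-methylbut-3-en-2-yl)-1-benzofuran-4,6-diol (target)
Conditions: HCl (cat.), MeOH, 40 °C
Reagents that add atoms: none
Why: Acid-catalysed acetal exchange with methanol should remove the three MOM ethers under conditions too mild to protonate the monosubstituted alkene of the 1,1-dimethylallyl group.

**Compound list**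

1 | 2,4,6-trihydroxybenzaldehyde | O=Cc1c(O)cc(O)cc1O | starting material
2 | 2-hydroxy-4,6-bis(methoxymethoxy)benzaldehyde | O=Cc1c(O)cc(OCOC)cc1OCOC | intermediate
3 | 1-bromo-3-methylbut-2-ene (prenyl bromide) | CC(C)=CCBr | starting material
4 | 2,4-bis(methoxymethoxy)-6-[(3-methylbut-2-en-1-yl)oxy]benzaldehyde | O=Cc1c(OCC=C(C)C)cc(OCOC)cc1OCOC | intermediate
5 | Claisen dienone, racemic 2,4-bis(methoxymethoxy)-5-(2-methylbut-3-en-2-yl)-6-oxocyclohexa-1,3-diene-1-carbaldehyde (not isolated) | O=CC1=C(OCOC)C=C(OCOC)C(C(C)(C)C=C)C1=O | intermediate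
6 | 2-hydroxy-4,6-bis(methoxymethoxy)-3-(2-methylbut-3-en-2-yl)benzaldehyde | O=Cc1c(O)c(C(C)(C)C=C)c(OCOC)cc1OCOC | intermediate
7 | 2-ethynyl-3,5-bis(methoxymethoxy)-6-(2-methylbut-3-en-2-yl)phenol | C#Cc1c(O)c(C(C)(C)C=C)c(OCOC)cc1OCOC | intermediate
8 | 1-iodo-3,5-dimethoxybenzene | COc1cc(I)cc(OC)c1 | starting material
9 | iminium chloride, N-[(2-iodo-4,6-dimethoxyphenyl)methylidene]-N-methylmethanaminium chloride (not isolated) | C[N+](C)=Cc1c(I)cc(OC)cc1OC.[Cl-] | intermediate
10 | 2-iodo-4,6-dimethoxybenzaldehyde | O=Cc1c(I)cc(OC)cc1OC | intermediate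
11 | 2,4-dihydroxy-6-iodobenzaldehyde | O=Cc1c(I)cc(O)cc1O | intermediate
12 | 2-hydroxy-6-iodo-4-(methoxymethoxy)benzaldehyde | O=Cc1c(I)cc(OCOC)cc1O | intermediate
13 | diarylalkyne, 2-hydroxy-6-{[2-hydroxy-4,6-bis(methoxymethoxy)-3-(2-methylbut-3-en-2-yl)phenyl]ethynyl}-4-(methoxymethoxy)benzaldehyde (not isolated) | O=Cc1c(C#Cc2c(O)c(C(C)(C)C=C)c(OCOC)cc2OCOC)cc(OCOC)cc1O | intermediate
14 | 2-[4,6-bis(methoxymethoxy)-7-(2-methylbut-3-en-2-yl)-1-benzofuran-2-yl]-6-hydroxy-4-(methoxymethoxy)benzaldehyde | C=CC(C)(C)c1c(OCOC)cc(OCOC)c2cc(-c3cc(OCOC)cc(O)c3C=O)oc12 | intermediate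
15 | 3-[4,6-bis(methoxymethoxy)-7-(2-methylbut-3-en-2-yl)-1-benzofuran-2-yl]-2-(hydroxymethyl)-5-(methoxymethoxy)phenol | C=CC(C)(C)c1c(OCOC)cc(OCOC)c2cc(-c3cc(OCOC)cc(O)c3CO)oc12 | intermediate
16 | 2-methylprop-1-ene (isobutene) | C=C(C)C | starting material
17 | ortho-quinone methide, 5-[4,6-bis(methoxymethoxy)-7-(2-methylbut-3-en-2-yl)-1-benzofuran-2-yl]-3-(methoxymethoxy)-6-methylidenecyclohexa-2,4-dien-1-one (not isolated) | C=C1C(=O)C=C(OCOC)C=C1c1cc2c(OCOC)cc(OCOC)c(C(C)(C)C=C)c2o1 | intermediate
18 | 2-[7-(methoxymethoxy)-2,2-dimethyl-3,4-dihydro-2H-chromen-5-yl]-4,6-bis(methoxymethoxy)-7-(2-methylbut-3-en-2-yl)-1-benzofuran | C=CC(C)(C)c1c(OCOC)cc(OCOC)c2cc(-c3cc(OCOC)cc4c3CCC(C)(C)O4)oc12 | intermediate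
19 | 2-(7-hydroxy-2,2-dimethyl-3,4-dihydro-2H-chromen-5-yl)-7-(2-methylbut-3-en-2-yl)-1-benzofuran-4,6-diol | C=CC(C)(C)c1c(O)cc(O)c2cc(-c3cc(O)cc4c3CCC(C)(C)O4)oc12 | target

**Step count and risks**

Total step count: 11. Longest linear sequence: 8 steps (steps 1 to 4, then 8 to 11).

Steps most likely to fail:

Step 10. Self-addition and oligomerisation of the quinone methide may outpace its capture by the volatile, only moderately nucleophilic alkene. The fallback builds the chroman on fragment B before the union, by known chemistry. It sets out from 12: addition of 2-methylprop-1-en-1-ylmagnesium bromide (3 equiv, THF, 0 °C) should give racemic 2-(1-hydroxy-3-methylbut-2-en-1-yl)-3-iodo-5-(methoxymethoxy)phenol F1. Mild acid (pyridinium p-toluenesulfonate, toluene, 60 °C) should dehydrate F1 to a vinyl quinone methide that closes by oxa-6π electrocyclisation to 5-iodo-7-(methoxymethoxy)-2,2-dimethyl-2H-chromene F2. Diimide reduction (p-toluenesulfonyl hydrazide, NaOAc, DME/H2O, reflux), which leaves the aryl iodide alone, should give 5-iodo-7-(methoxymethoxy)-2,2-dimethyl-3,4-dihydro-2H-chromene F3. Coupling and cyclisation of F3 with 7 under the conditions of step 8 comes back to the route at 18, so that steps 9 and 10 fall away.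

Step 4. Under the basic conditions the aldehyde, flanked on both sides and conjugated to a phenoxide, may add the diazophosphonate anion too slowly, and the ethynylphenol may cyclise prematurely. The fallback postpones the Claisen rearrangement. It sets out from 4: the same homologation on this phenol-free aldehyde should give 2-ethynyl-1,5-bis(methoxymethoxy)-3-[(3-methylbut-2-en-1-yl)oxy]benzene F4. Sonogashira coupling with 12 (PdCl2(PPh3)2, CuI, Et3N, DMF, rt) should give 2-{[2,4-bis(methoxymethoxy)-6-[(3-methylbut-2-en-1-yl)oxy]phenyl]ethynyl}-6-hydroxy-4-(methoxymethoxy)benzaldehyde F5. Claisen rearrangement of F5 (PhNEt2, 190 °C) should unveil the phenol of 13, now isolated, and Cs2CO3 in DMF at 60 °C should close the furan ring, coming back to the route at 14.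

Step 8. Copper-mediated cycloisomerisation of the free ethynylphenol before cross-coupling, and oxidative homocoupling of the alkyne, may consume 7. The fallback makes the C2–aryl bond after the furan ring. It sets out from 7: Cs2CO3 in DMF at 60 °C should give 4,6-bis(methoxymethoxy)-7-(2-methylbut-3-en-2-yl)-1-benzofuran F6. Iridium-catalysed C2–H borylation ([Ir(OMe)(cod)]2, 4,4'-di-tert-butyl-2,2'-bipyridine, bis(pinacolato)diboron, THF, 50 °C) should give 2-[4,6-bis(methoxymethoxy)-7-(2-methylbut-3-en-2-yl)-1-benzofuran-2-yl]-4,4,5,5-tetramethyl-1,3,2-dioxaborolane F7. Suzuki–Miyaura coupling of F7 with 12 (Pd(dppf)Cl2, K3PO4, dioxane/H2O, 80 °C) comes back to the route at 14.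

**Further compounds**

F1 | step 10 | racemic 2-(1-hydroxy-3-methylbut-2-en-1-yl)-3-iodo-5-(methoxymethoxy)phenol | CC(C)=CC(O)c1c(I)cc(OCOC)cc1O
F2 | step 10 | 5-iodo-7-(methoxymethoxy)-2,2-dimethyl-2H-chromene | CC1(C)C=Cc2c(I)cc(OCOC)cc2O1
F3 | step 10 | 5-iodo-7-(methoxymethoxy)-2,2-dimethyl-3,4-dihydro-2H-chromene | CC1(C)CCc2c(I)cc(OCOC)cc2O1
F4 | step 4 | 2-ethynyl-1,5-bis(methoxymethoxy)-3-[(3-methylbut-2-en-1-yl)oxy]benzene | C#Cc1c(OCC=C(C)C)cc(OCOC)cc1OCOC
F5 | step 4 | 2-{[2,4-bis(methoxymethoxy)-6-[(3-methylbut-2-en-1-yl)oxy]phenyl]ethynyl}-6-hydroxy-4-(methoxymethoxy)benzaldehyde | O=Cc1c(C#Cc2c(OCC=C(C)C)cc(OCOC)cc2OCOC)cc(OCOC)cc1O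
F6 | step 8 | 4,6-bis(methoxymethoxy)-7-(2-methylbut-3-en-2-yl)-1-benzofuran | C=CC(C)(C)c1c(OCOC)cc(OCOC)c2ccoc12
F7 | step 8 | 2-[4,6-bis(methoxymethoxy)-7-(2-methylbut-3-en-2-yl)-1-benzofuran-2-yl]-4,4,5,5-tetramethyl-1,3,2-dioxaborolane | C=CC(C)(C)c1c(OCOC)cc(OCOC)c2cc(B3OC(C)(C)C(C)(C)O3)oc12
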